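Every substrate molecule charged stays somewhere, so the products, the remaining substrate and any form I cannot see add up to the whole charge at each moment.

in all of them: substrate 0.30 M
- grey: first nucleophile 0.60 M; second nucleophile 0.60 M; the very flask that is asked about, followed so far
- flask: first nucleophile 0.600 M; second nucleophile 0.600 M; time 3.0 h

grey run (percent of the substrate charged)

| time / min | other capture product / % | target / % |
|---|---|---|
| 15.0 | 29.7 | 12.2 |
| 30.0 | 46.0 | 16.5 |
| 40.0 | 54.6 | 18.8 |
| 60.0 | 63.2 | 21.8 |
| 80.0 | 63.8 | 21.7 |

(standard deviation of a reading: 1 percentage point)

* ratio of other capture product to target at 25 s
* ratio of other capture product to target at 8.0 min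
* ratio of other capture product to target at 3.0 h



The grey run has the charges of the flask asked about, so the two differ in where they stop: 80.0 min against 3.0 h. I read two things from the first reading, at 15.0 min, and both carry its scatter. If substrate loss is first-order and the two products count what has gone, the substrate lifetime τ is 27.6 min.

My quantity is S = 2.43, the selectivity factor: the ratio of other capture product to target in the first reading, multiplied by the charge of first nucleophile over that of second nucleophile. I assume that both nucleophiles capture one common precursor, each in proportion to its concentration. So I expect early ratios near S, and at equal charges S/(1+S) = 70.9% of the substrate should end as other capture product.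

At 80.0 min, τ leaves 5.52% of the substrate, yet the two product readings leave 14.5% unaccounted, which is more than that, so I put about 9 percentage points in something unread. The flask runs on for 100 min, longer than τ. If the unread part comes from target, I expect a final ratio above 3.27.

The forecast differs at the end: for the three times asked, in order, it gives 2.2, 2.4 and 2.92, holding that “with nothing moving after 60 min, the plateau should hold at about 2.9”.

In the same order the flask gives 2.45, 2.59 and 4.51, the last higher than the forecast.

    substrate → intermediate (k = 6.00 × 10⁻⁴ s⁻¹)
    first nucleophile + intermediate → target (k = 0.160 M⁻¹ s⁻¹)
    second nucleophile + intermediate → other capture product (k = 0.340 M⁻¹ s⁻¹)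
    target ⇌ isomer of the product (K = 2.00, k = 1.00 × 10⁻⁴ s⁻¹)
    first nucleophile ⇌ dormant form (K = 0.230, k = 0.0200 s⁻¹)

At 3.00 h the flask holds 69.6% other capture product, 15.4% target and 14.8% isomer of the product, and target, each step taken net, is made at 0.0384 of the rate at which it is used up, so it is made more slowly than it goes. The neighbour is charged with 0.15 M of second nucleophile and the same first nucleophile. For it, S gives an early ratio of 0.609, and at 25 s that neighbour shows 0.616.

(All runs were generated by integration on assumed constants; the scatter is artificial.)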